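| setting | autumn | spring | midnight | south-east | west |
|---|---|---|---|---|---|
| E | 20 mM | 20 mM | 20 mM | 20 mM | 20 mM |
| Z | 20 mM | 20 mM | 20 mM | 20 mM | 20 mM |
| X | 17 mM | 26 mM | 44 mM | 20.0 mM | 40.0 mM |
| L | 70 µM | 70 µM | 70 µM | 70 µM | 70 µM |
| remark | run made earlier | run made earlier | run made earlier |  |  |
| time |  |  |  | 20 h | 20 h |

| run | time / h | Q / % | D / % |
|---|---|---|---|
| autumn | 1.50 | 19 | 9 |
| autumn | 4.00 | 23 | 13 |
| autumn | 8.00 | 24 | 8 |
| autumn | 20.0 | 24 | 10 |
| spring | 5.00 | 28 | 17 |
| spring | 10.0 | 33 | 17 |
| spring | 15.0 | 34 | 16 |
| spring | 20.0 | 35 | 12 |
| midnight | 1.50 | 38 | 19 |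
| midnight | 4.00 | 42 | 30 |
| midnight | 8.00 | 43 | 31 |
| midnight | 20.0 | 47 | 30 |

(each reading ± 2 percentage points)

- L is single-handed; E and Z are mirror images of each other, charged as a racemate, each of them at the stated concentration
- steps that have been proposed: 2 L <-> G; X -> J; X + L + E -> L + Q; X + L + Z -> L + D
- an excess is the difference of the two amounts in percent of their sum
- an excess is below zero if the other one leads

- which of the two ends with the higher excess of Q over D in the product ("neither" if they lie within 2 percentage points) (south-east / west / neither)
- excess of Q over D in the product at the end, south-east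
- excess of Q over D in the product at the end, west

- The runs held E and Z at 20 mM each and L at 70 µM, and they differ in X: 17 mM, 26 mM and 44 mM.
- Fastest rung, the first hours: Q and D climb together with Q ahead, and after 1.50 h the midnight run reads 38% Q and 19% D.
- Slowest rung, the plateau: autumn Q reads 23% at 4.00 h and 24% at 20.0 h, a move within the scatter of 2 percentage points, so I read the late readings as end states.
- Both product steps carry the same X and L, so these cancel from the ratio of the two fractional losses. I therefore used the selectivity factor s, the logarithm of the fraction of E left divided by that of the fraction of Z left, as a constant of the flask.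
- I wrote u for the logarithm of one over the fraction of Z left. Mean plateau readings give u = 0.232 in autumn, 0.357 in spring and 0.933 in midnight. Pooled with the same means of Q, they read s = 2.56.
- The cheapest step was to interpolate u straight between neighbouring X charges, which keeps the X lost to X → J inside the readings: u = 0.273 for south-east and 0.805 for west.
- My excess is then 35.6% in south-east, higher than the 22.5% in west.
- The forecast chose south-east, with 40% and 26%, both above mine, on the ground that “ln(E left)/ln(Z left) gives s ≈ 3 in all three runs”.

    2 L ⇌ G, settled at all times (K = 81000 M⁻¹)
    X → J (k = 0.180 h⁻¹)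
    X + L + E → L + Q (k = 2.00 × 10⁶ M⁻² h⁻¹)
    X + L + Z → L + D (k = 7.60 × 10⁵ M⁻² h⁻¹)

- The flasks ended with an excess of Q over D of 35.7% in south-east and 22.3% in west, so south-east leads. The gap comes from the X charge: west reads 22.3%, and 35.7% with that difference taken away. West's 44% of the charged Z left at the end gives, through s, 11.9% of the charged E left, and the west flask has 11% of the charged E left.
- With 16 mM of X, otherwise like west, 80% of the charged Z is left at the end, so s gives an excess of 37.0%. The computed value is 37.8%.

All runs are calculated with constants of no real substance; noise was put on by code.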